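The isoflavan is disconnected across its pyran ring at C3–C4 and O1–C2. On ring A the unsubstituted benzylic methylene C4 sits ortho to O1, so the unit O1–C8a–C4a–C4 is a masked ortho-quinone methide; C3, with C2 and ring B attached, maps onto the enolate of an arylacetic acid. One carbene-catalysed formal [4+2] annulation unites the two, creating both bonds, the heterocycle (as a lactone) and the only stereocentre, C3. Its precursors are a ring A 2-silyloxybenzyl bromide (5) and the 4-nitrophenyl ester (18) of the benzyl-protected, reverse-prenylated ring B arylacetic acid. Lactone reduction, Mitsunobu closure and debenzylation finish the synthesis.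

Key step: step 14

Assumption: the (5aS,10bR) antipode of the aminoindanol triazolium salt is taken to give the (S)-lactone; the sense would be checked on a first small run, and the equally available (5aR,10bS) salt would be used if the (R)-lactone formed.

Design remarks:
- The target, lactone 21, diol 22 and chroman 23 are all (S) at C3. The CIP order C2 > ring B carbon > C4 > H holds at every oxidation level of C2, so the descriptor does not change.
- Ring B is alkylated in the order O4 (prenyl), O3 (benzyl), O2 (methyl) before the Claisen step. Each alkylation then has one reactive oxygen, and the rearrangement has one free ortho position (C5).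
- Bromide 5 is doubly activated (ortho silyloxy, para benzyloxy) and labile. It is made last under neutral conditions and used at once.

**Ring A fragment**

Step 1
Reactants: 1 2,4-dihydroxybenzaldehyde
Product: 2 4-(benzyloxy)-2-hydroxybenzaldehyde
Conditions: BnBr (1.0 equiv), NaHCO3, MeCN, reflux
Reagents that add atoms: benzyl bromide, BrCc1ccccc1
Why: Williamson etherification under weak base; hydrogencarbonate ionises only the 4-OH (para to the formyl group, not held in the intramolecular hydrogen bond), so mono-benzylation at O4 is expected.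

Step 2
Reactants: 2 4-(benzyloxy)-2-hydroxybenzaldehyde
Product: 3 4-(benzyloxy)-2-[(tert-butyldimethylsilyl)oxy]benzaldehyde
Conditions: TBSCl, imidazole, DMF, 20 °C
Reagents that add atoms: tert-butyldimethylsilyl chloride, CC(C)(C)[Si](C)(C)Cl
Why: Imidazole-promoted O-silylation of the remaining phenol; this oxygen becomes O1 and its silyl group is the fluoride trigger of the key step.

Step 3
Reactants: 3 4-(benzyloxy)-2-[(tert-butyldimethylsilyl)oxy]benzaldehyde
Product: 4 {4-(benzyloxy)-2-[(tert-butyldimethylsilyl)oxy]phenyl}methanol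
Conditions: NaBH4, THF/MeOH, −10 °C, then aq. NH4Cl
Reagents that add atoms: none
Why: Chemoselective borohydride reduction of the aldehyde; low temperature and a prompt buffered quench should stop the aryl silyl group migrating to the new benzylic alkoxide.

Step 4
Reactants: 4 {4-(benzyloxy)-2-[(tert-butyldimethylsilyl)oxy]phenyl}methanol
Product: 5 tert-butyl[5-(benzyloxy)-2-(bromomethyl)phenoxy]dimethylsilane
Conditions: CBr4, PPh3, CH2Cl2, 0 °C; rapid filtration through a short silica pad, used immediately
Reagents that add atoms: carbon tetrabromide, BrC(Br)(Br)Br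
Why: Appel reaction converts the primary benzylic alcohol into the bromide under neutral, acid-free conditions that leave the silyl and benzyl ethers intact.

**Ring B fragment**

Step 5
Reactants: 6 2,3,4-trihydroxybenzaldehyde; 7 prenyl bromide (1-bromo-3-methylbut-2-ene)
Product: 8 2,3-dihydroxy-4-[(3-methylbut-2-en-1-yl)oxy]benzaldehyde
Conditions: NaHCO3, DMF, 20 to 40 °C
Reagents that add atoms: none
Why: Williamson etherification under weak base; the 4-OH (para to the formyl group) is the most acidic and the only unchelated acidic site, so the reactive allylic bromide should alkylate O4 selectively.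

Step 6
Reactants: 8 2,3-dihydroxy-4-[(3-methylbut-2-en-1-yl)oxy]benzaldehyde
Product: 10 3-(benzyloxy)-2-hydroxy-4-[(3-methylbut-2-en-1-yl)oxy]benzaldehyde, via disodium salt 9 (not isolated)
Conditions: NaH (2.2 equiv), DMSO, 20 °C; BnBr (1.0 equiv); dilute aq. HCl work-up
Reagents that add atoms: benzyl bromide, BrCc1ccccc1
Why: Regioselective Williamson alkylation of a preformed dianion; sodium is chelated between O2 and the formyl oxygen, so the more basic, unchelated O3 phenoxide should take the single equivalent of benzyl bromide.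

Step 7
Reactants: 10 3-(benzyloxy)-2-hydroxy-4-[(3-methylbut-2-en-1-yl)oxy]benzaldehyde
Product: 11 3-(benzyloxy)-2-methoxy-4-[(3-methylbut-2-en-1-yl)oxy]benzaldehyde
Conditions: MeI, K2CO3, DMF, 40 °C
Reagents that add atoms: iodomethane, CI
Why: Williamson O-methylation of the last, hydrogen-bonded phenol, which is now the only acidic site; this fixes the 2-methoxy group of ring B.

Step 8
Reactants: 11 3-(benzyloxy)-2-methoxy-4-[(3-methylbut-2-en-1-yl)oxy]benzaldehyde
Product: 12 3-(benzyloxy)-4-hydroxy-2-methoxy-5-(2-methylbut-3-en-2-yl)benzaldehyde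
Conditions: PhNEt2, 190 °C, sealed tube, argon
Reagents that add atoms: none
Why: Aromatic Claisen rearrangement ([3,3]-sigmatropic shift); the prenyl unit is delivered with allylic inversion to C5, the only ortho position bearing hydrogen, and enolisation gives the 1,1-dimethylallyl phenol, while the basic solvent suppresses acid-catalysed cyclisation onto the vinyl group.

Step 9
Reactants: 12 3-(benzyloxy)-4-hydroxy-2-methoxy-5-(2-methylbut-3-en-2-yl)benzaldehyde
Product: 13 3,4-bis(benzyloxy)-2-methoxy-5-(2-methylbut-3-en-2-yl)benzaldehyde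
Conditions: BnBr, K2CO3, DMF, 60 °C
Reagents that add atoms: benzyl bromide, BrCc1ccccc1
Why: Williamson etherification of the only free phenol; the oxygen is hindered but acidic (para to the formyl group) and should alkylate with benzyl bromide on warming.

Step 10
Reactants: 13 3,4-bis(benzyloxy)-2-methoxy-5-(2-methylbut-3-en-2-yl)benzaldehyde
Product: 14 1,2-bis(benzyloxy)-3-methoxy-4-(2-methoxyethenyl)-6-(2-methylbut-3-en-2-yl)benzene (E/Z mixture)
Conditions: Ph3P(CH2OMe)Cl, KOtBu, THF, 0 to 20 °C
Reagents that add atoms: (methoxymethyl)triphenylphosphonium chloride, [Cl-].COC[P+](c1ccccc1)(c1ccccc1)c1ccccc1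
Why: Wittig olefination of the non-enolisable aldehyde with the methoxymethylene ylide adds, as an enol ether, the one carbon that becomes C2.

Step 11
Reactants: 14 1,2-bis(benzyloxy)-3-methoxy-4-(2-methoxyethenyl)-6-(2-methylbut-3-en-2-yl)benzene
Product: 15 2-[3,4-bis(benzyloxy)-2-methoxy-5-(2-methylbut-3-en-2-yl)phenyl]acetaldehyde
Conditions: 2 M aq. HCl, THF, 40 °C; crude product used directly
Reagents that add atoms: water, O
Why: Acid-catalysed enol ether hydrolysis (protonation at the benzylic carbon, then hydration of the oxocarbenium ion) unmasks the arylacetaldehyde; benzyl ethers and the isolated vinyl group are inert to dilute aqueous acid.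

Step 12
Reactants: 15 2-[3,4-bis(benzyloxy)-2-methoxy-5-(2-methylbut-3-en-2-yl)phenyl]acetaldehyde
Product: 16 2-[3,4-bis(benzyloxy)-2-methoxy-5-(2-methylbut-3-en-2-yl)phenyl]acetic acid
Conditions: NaClO2, NaH2PO4, 2-methylbut-2-ene, t-BuOH/H2O, 0 to 20 °C
Reagents that add atoms: sodium chlorite, [Na+].[O-]Cl=O
Why: Pinnick oxidation takes the aldehyde to the acid without touching the terminal alkene or the electron-rich ring, because 2-methylbut-2-ene consumes the hypochlorous acid.

Step 13
Reactants: 16 2-[3,4-bis(benzyloxy)-2-methoxy-5-(2-methylbut-3-en-2-yl)phenyl]acetic acid; 17 4-nitrophenol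
Product: 18 4-nitrophenyl 2-[3,4-bis(benzyloxy)-2-methoxy-5-(2-methylbut-3-en-2-yl)phenyl]acetate
Conditions: DCC, DMAP (cat.), CH2Cl2, 0 to 20 °C
Reagents that add atoms: none
Why: Steglich carbodiimide esterification gives the activated aryl ester, whose 4-nitrophenoxide leaving group allows the carbene to form the acyl azolium.

**Key step and endgame**

Step 14
Reactants: 18 4-nitrophenyl 2-[3,4-bis(benzyloxy)-2-methoxy-5-(2-methylbut-3-en-2-yl)phenyl]acetate; 5 tert-butyl[5-(benzyloxy)-2-(bromomethyl)phenoxy]dimethylsilane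
Product: 21 (3S)-7-(benzyloxy)-3-[3,4-bis(benzyloxy)-2-methoxy-5-(2-methylbut-3-en-2-yl)phenyl]-3,4-dihydro-2H-chromen-2-one, via azolium enolate 19 (not isolated), via ortho-quinone methide 20 (not isolated)
Conditions: (5aS,10bR)-2-mesityl-5a,10b-dihydro-4H,6H-indeno[2,1-b][1,2,4]triazolo[4,3-d][1,4]oxazin-2-ium tetrafluoroborate (15 mol %), CsF, 18-crown-6, 4 Å MS, THF, −20 °C, slow addition of 5 (1.5 equiv); AcOH quench at −20 °C
Reagents that add atoms: none
Why: The triazolylidene, freed from its salt by fluoride, displaces 4-nitrophenoxide from 18 and the acidified α-proton is removed to give azolium enolate 19, while fluoride desilylates 5 and the phenoxide expels bromide to give ortho-quinone methide 20; the enolate carbon (C3) adds to the exocyclic CH2 (C4) with rearomatisation of ring A, and the ring A phenoxide then acylates on the acyl azolium and releases the carbene. The closest known reaction type is the carbene-catalysed formal [4+2] annulation of fluoride-generated ortho-quinone methides with azolium enolates from activated acetic esters, which gives 3-substituted 3,4-dihydrocoumarins. The pyranone ring closes by 6-exo-trig lactonisation of O1 onto the acyl azolium carbonyl (C2). C3 is set in the C3–C4 bond formation, where the fused aminoindanol framework of the carbene shields one face of the enolate and the planar methide approaches the open face. The step needs enolate C-alkylation to outrun methide self-condensation and capture by 4-nitrophenoxide, and it needs the acidic C3–H of the product to stay configurationally intact. The 7-benzyloxy group stabilises the methide, the unsubstituted C4 makes it unhindered and leaves no second stereocentre, the ortho-methoxy group twists ring B out of conjugation with the lactone enolate, and slow addition, low temperature and an acidic quench limit exposure to base.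

Step 15
Reactants: 21 (3S)-7-(benzyloxy)-3-[3,4-bis(benzyloxy)-2-methoxy-5-(2-methylbut-3-en-2-yl)phenyl]-3,4-dihydro-2H-chromen-2-one
Product: 22 (2S)-3-[4-(benzyloxy)-2-hydroxyphenyl]-2-[3,4-bis(benzyloxy)-2-methoxy-5-(2-methylbut-3-en-2-yl)phenyl]propan-1-ol
Conditions: LiAlH4, THF, −20 to 0 °C
Reagents that add atoms: none
Why: Hydride reduction of the aryl ester lactone to the primary alcohol and the ring A phenol; the reactive phenyl ester should be reduced faster than C3–H is enolised at low temperature, and the ethers and the alkene are inert.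

Step 16
Reactants: 22 (2S)-3-[4-(benzyloxy)-2-hydroxyphenyl]-2-[3,4-bis(benzyloxy)-2-methoxy-5-(2-methylbut-3-en-2-yl)phenyl]propan-1-ol
Product: 23 (3S)-7-(benzyloxy)-3-[3,4-bis(benzyloxy)-2-methoxy-5-(2-methylbut-3-en-2-yl)phenyl]-3,4-dihydro-2H-chromene
Conditions: PPh3, DIAD, THF (0.02 M), 0 to 20 °C
Reagents that add atoms: none
Why: Mitsunobu etherification; the phenol O1 displaces the activated primary hydroxyl at C2 in a 6-exo-tet closure, and because substitution occurs at the CH2 carbon the neighbouring stereocentre C3 is untouched.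

Step 17
Reactants: 23 (3S)-7-(benzyloxy)-3-[3,4-bis(benzyloxy)-2-methoxy-5-(2-methylbut-3-en-2-yl)phenyl]-3,4-dihydro-2H-chromene
Product: 24 3-methoxy-4-[(3S)-7-hydroxy-3,4-dihydro-2H-chromen-3-yl]-6-(2-methylbut-3-en-2-yl)benzene-1,2-diol (CNP0167796.2)
Conditions: BCl3, pentamethylbenzene, CH2Cl2, −78 °C; then CHCl3/MeOH, −78 °C
Reagents that add atoms: none
Why: Lewis-acid cleavage of the three aryl benzyl ethers with pentamethylbenzene as a non-basic benzyl cation scavenger (Friedel–Crafts capture), chosen because hydrogenolysis would reduce the vinyl group; the methyl ether and the unactivated terminal alkene should survive at −78 °C.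

**Compound list**

1 | 2,4-dihydroxybenzaldehyde | O=Cc1ccc(O)cc1O | starting material
2 | 4-(benzyloxy)-2-hydroxybenzaldehyde | O=Cc1ccc(OCc2ccccc2)cc1O | intermediate
3 | 4-(benzyloxy)-2-[(tert-butyldimethylsilyl)oxy]benzaldehyde | O=Cc1ccc(OCc2ccccc2)cc1O[Si](C)(C)C(C)(C)C | intermediate
4 | {4-(benzyloxy)-2-[(tert-butyldimethylsilyl)oxy]phenyl}methanol | OCc1ccc(OCc2ccccc2)cc1O[Si](C)(C)C(C)(C)C | intermediate
5 | tert-butyl[5-(benzyloxy)-2-(bromomethyl)phenoxy]dimethylsilane | BrCc1ccc(OCc2ccccc2)cc1O[Si](C)(C)C(C)(C)C | intermediate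
6 | 2,3,4-trihydroxybenzaldehyde | O=Cc1ccc(O)c(O)c1O | starting material
7 | prenyl bromide (1-bromo-3-methylbut-2-ene) | CC(C)=CCBr | starting material
8 | 2,3-dihydroxy-4-[(3-methylbut-2-en-1-yl)oxy]benzaldehyde | O=Cc1ccc(OCC=C(C)C)c(O)c1O | intermediate
9 | disodium salt (2,3-bis-phenoxide) of 8, formed in the flask, not isolated | [Na+].[Na+].O=Cc1ccc(OCC=C(C)C)c([O-])c1[O-] | intermediate
10 | 3-(benzyloxy)-2-hydroxy-4-[(3-methylbut-2-en-1-yl)oxy]benzaldehyde | O=Cc1ccc(OCC=C(C)C)c(OCc2ccccc2)c1O | intermediate
11 | 3-(benzyloxy)-2-methoxy-4-[(3-methylbut-2-en-1-yl)oxy]benzaldehyde | COc1c(C=O)ccc(OCC=C(C)C)c1OCc1ccccc1 | intermediate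
12 | 3-(benzyloxy)-4-hydroxy-2-methoxy-5-(2-methylbut-3-en-2-yl)benzaldehyde | COc1c(C=O)cc(C(C)(C)C=C)c(O)c1OCc1ccccc1 | intermediate
13 | 3,4-bis(benzyloxy)-2-methoxy-5-(2-methylbut-3-en-2-yl)benzaldehyde | COc1c(C=O)cc(C(C)(C)C=C)c(OCc2ccccc2)c1OCc1ccccc1 | intermediate
14 | 1,2-bis(benzyloxy)-3-methoxy-4-(2-methoxyethenyl)-6-(2-methylbut-3-en-2-yl)benzene, E/Z mixture | COC=Cc1cc(C(C)(C)C=C)c(OCc2ccccc2)c(OCc2ccccc2)c1OC | intermediate
15 | 2-[3,4-bis(benzyloxy)-2-methoxy-5-(2-methylbut-3-en-2-yl)phenyl]acetaldehyde | O=CCc1cc(C(C)(C)C=C)c(OCc2ccccc2)c(OCc2ccccc2)c1OC | intermediate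
16 | 2-[3,4-bis(benzyloxy)-2-methoxy-5-(2-methylbut-3-en-2-yl)phenyl]acetic acid | OC(=O)Cc1cc(C(C)(C)C=C)c(OCc2ccccc2)c(OCc2ccccc2)c1OC | intermediate
17 | 4-nitrophenol | Oc1ccc(cc1)[N+](=O)[O-] | starting material
18 | 4-nitrophenyl 2-[3,4-bis(benzyloxy)-2-methoxy-5-(2-methylbut-3-en-2-yl)phenyl]acetate | O=C(Cc1cc(C(C)(C)C=C)c(OCc2ccccc2)c(OCc2ccccc2)c1OC)Oc1ccc(cc1)[N+](=O)[O-] | intermediate
19 | azolium enolate: enolate of the ring B arylacetyl unit bound through its acyl carbon to the carbene carbon of the (5aS,10bR)-2-mesityl triazolium catalyst, zwitterion, enolate geometry not specified, not isolated | COc1c(OCc2ccccc2)c(OCc2ccccc2)c(C(C)(C)C=C)cc1C=C([O-])c1n2[C@@H]3c4ccccc4C[C@@H]3OCc2n[n+]1-c1c(C)cc(C)cc1C | intermediate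
20 | ortho-quinone methide: 3-(benzyloxy)-6-methylidenecyclohexa-2,4-dien-1-one, not isolated | C=C1C=CC(OCc2ccccc2)=CC1=O | intermediate
21 | (3S)-7-(benzyloxy)-3-[3,4-bis(benzyloxy)-2-methoxy-5-(2-methylbut-3-en-2-yl)phenyl]-3,4-dihydro-2H-chromen-2-one | COc1c(OCc2ccccc2)c(OCc2ccccc2)c(C(C)(C)C=C)cc1[C@H]1C(=O)Oc2cc(OCc3ccccc3)ccc2C1 | intermediate
22 | (2S)-3-[4-(benzyloxy)-2-hydroxyphenyl]-2-[3,4-bis(benzyloxy)-2-methoxy-5-(2-methylbut-3-en-2-yl)phenyl]propan-1-ol | COc1c(OCc2ccccc2)c(OCc2ccccc2)c(C(C)(C)C=C)cc1[C@H](Cc1ccc(OCc2ccccc2)cc1O)CO | intermediate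
23 | (3S)-7-(benzyloxy)-3-[3,4-bis(benzyloxy)-2-methoxy-5-(2-methylbut-3-en-2-yl)phenyl]-3,4-dihydro-2H-chromene | COc1c(OCc2ccccc2)c(OCc2ccccc2)c(C(C)(C)C=C)cc1[C@H]1COc2cc(OCc3ccccc3)ccc2C1 | intermediate
24 | 3-methoxy-4-[(3S)-7-hydroxy-3,4-dihydro-2H-chromen-3-yl]-6-(2-methylbut-3-en-2-yl)benzene-1,2-diol | C=CC(C)(C)c1cc([C@H]2COc3cc(O)ccc3C2)c(OC)c(O)c1O | target

**Totals**

Total step count: 17.
Longest linear sequence: 13 steps (steps 5 to 17, from 6 to 24); the ring A branch (steps 1 to 4) joins at step 14.

**Steps most likely to fail**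

1. Step 14. What may go wrong: weak facial discrimination at C3, base-mediated epimerisation of the α-aryl lactone, or loss of the methide to self-condensation (or of the carbene to benzylation by 5) before the enolate captures it. Fallback, auxiliary-controlled alkylation, setting out from acid 16 and bromide 5 and returning at diol 22: acid 16 would be activated as its pivaloyl mixed anhydride (PivCl, Et3N, THF) and joined to lithiated (4S)-4-benzyl-1,3-oxazolidin-2-one to give (4S)-4-benzyl-3-{[3,4-bis(benzyloxy)-2-methoxy-5-(2-methylbut-3-en-2-yl)phenyl]acetyl}-1,3-oxazolidin-2-one F1. Its chelated sodium (Z)-enolate (NaN(SiMe3)2, THF, −78 °C) would be alkylated by bromide 5 on the face remote from the auxiliary benzyl group (Evans alkylation), which should give (4S)-4-benzyl-3-[(2S)-2-[3,4-bis(benzyloxy)-2-methoxy-5-(2-methylbut-3-en-2-yl)phenyl]-3-{4-(benzyloxy)-2-[(tert-butyldimethylsilyl)oxy]phenyl}propanoyl]-1,3-oxazolidin-2-one F2. LiBH4 (THF/MeOH, 0 °C) would remove the auxiliary reductively to give (2S)-2-[3,4-bis(benzyloxy)-2-methoxy-5-(2-methylbut-3-en-2-yl)phenyl]-3-{4-(benzyloxy)-2-[(tert-butyldimethylsilyl)oxy]phenyl}propan-1-ol F3, and Bu4NF (THF, 0 °C) would free the ring A phenol to give 22, after which steps 16 and 17 follow unchanged.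

2. Step 8. What may go wrong: thermal loss of the prenyl group, abnormal Claisen isomerisation of the 1,1-dimethylallyl unit, or cyclisation of the new phenol onto the vinyl group. Fallback, cross-coupling in place of the sigmatropic shift, setting out from 6 and returning at aldehyde 13: 2,3,4-trihydroxybenzaldehyde 6 would be benzylated at O3 and O4 (BnBr, 2 equiv, K2CO3, DMF; the chelated 2-OH reacts last) to give 3,4-bis(benzyloxy)-2-hydroxybenzaldehyde F4. This would be methylated (MeI, K2CO3, DMF) to 3,4-bis(benzyloxy)-2-methoxybenzaldehyde F5 and brominated para to the methoxy group (NBS, MeCN, 20 °C) to 3,4-bis(benzyloxy)-5-bromo-2-methoxybenzaldehyde F6. A γ-selective Suzuki–Miyaura coupling with 4,4,5,5-tetramethyl-2-(3-methylbut-2-en-1-yl)-1,3,2-dioxaborolane (Pd(OAc)2, a bulky electron-rich phosphine that favours the branched product such as 1,1'-bis(di-tert-butylphosphino)ferrocene, K3PO4, THF/H2O) would then give 13.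

3. Step 17. What may go wrong: hydrochlorination or cationic cyclisation at the vinyl group next to the freed 4'-OH, C-benzylation of the electron-rich rings, or partial loss of the methyl ether. Fallback, reductive electron-transfer cleavage in place of Lewis acid, setting out from 23 and arriving directly at target 24: lithium 4,4'-di-tert-butylbiphenylide in THF at −78 °C would cleave the three benzyl aryl ethers to the lithium phenoxides and toluene, leaving the isolated alkene, the methyl ether and the chroman untouched; a degassed NH4Cl quench would give 24.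

**Further compounds**

F1 | step 14 | (4S)-4-benzyl-3-{[3,4-bis(benzyloxy)-2-methoxy-5-(2-methylbut-3-en-2-yl)phenyl]acetyl}-1,3-oxazolidin-2-one | O=C(Cc1cc(C(C)(C)C=C)c(OCc2ccccc2)c(OCc2ccccc2)c1OC)N1[C@@H](Cc2ccccc2)COC1=O
F2 | step 14 | (4S)-4-benzyl-3-[(2S)-2-[3,4-bis(benzyloxy)-2-methoxy-5-(2-methylbut-3-en-2-yl)phenyl]-3-{4-(benzyloxy)-2-[(tert-butyldimethylsilyl)oxy]phenyl}propanoyl]-1,3-oxazolidin-2-one | COc1c(OCc2ccccc2)c(OCc2ccccc2)c(C(C)(C)C=C)cc1[C@H](Cc1ccc(OCc2ccccc2)cc1O[Si](C)(C)C(C)(C)C)C(=O)N1[C@@H](Cc2ccccc2)COC1=O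
F3 | step 14 | (2S)-2-[3,4-bis(benzyloxy)-2-methoxy-5-(2-methylbut-3-en-2-yl)phenyl]-3-{4-(benzyloxy)-2-[(tert-butyldimethylsilyl)oxy]phenyl}propan-1-ol | COc1c(OCc2ccccc2)c(OCc2ccccc2)c(C(C)(C)C=C)cc1[C@H](Cc1ccc(OCc2ccccc2)cc1O[Si](C)(C)C(C)(C)C)CO
F4 | step 8 | 3,4-bis(benzyloxy)-2-hydroxybenzaldehyde | O=Cc1ccc(OCc2ccccc2)c(OCc2ccccc2)c1O
F5 | step 8 | 3,4-bis(benzyloxy)-2-methoxybenzaldehyde | COc1c(C=O)ccc(OCc2ccccc2)c1OCc1ccccc1
F6 | step 8 | 3,4-bis(benzyloxy)-5-bromo-2-methoxybenzaldehyde | COc1c(C=O)cc(Br)c(OCc2ccccc2)c1OCc1ccccc1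
F0 | step 17 | none | none
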